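## The problem

The target is a bis-isoflavan in which two chromans hang on one benzene ring. Chroman 1 (ring A fused to the pyran O1–C2–C3–C4) carries ring B (2-hydroxy-4,5-dimethoxyphenyl) at C3 and ring D at C4. Ring D carries C3' of chroman 2 (ring A', O1'–C2'–C3'–C4') at D6, next to its attachment point D1. Ring D is therefore 1,2,3,5-tetrasubstituted (D1–C4, D2–OMe, D4–OH, D6–C3'): D1 is flanked on both sides, and D6 is meta to both ring oxygens, where electrophilic substitution of a resorcinol ether cannot place a carbon substituent. There are three stereocentres. C3 (R) and C4 (S) are adjacent and trans, so each can steer the other and the trans pair is also the more stable one. C3' (R) is insulated from them by ring D and must be set by a reagent. The free target has four phenols on electron-rich rings and a doubly benzylic C4–H, and any ortho-hydroxybenzhydrol at C4 ionises to an ortho-quinone methide under mild acid or heat, so oxidants, strong acid and late strong base must be avoided and D4–OH must stay distinguishable from D2–OMe. The enabling feature is the pair of adjacent carbon substituents at D1 and D6 beside the D2 methoxy group: this is the pattern left when a 3-methoxyaryne is inserted into the bond between the acyl carbon and the α-carbon of a β-ketoester. The acyl carbon (future C4, already bonded to ring A) ends on D1, and the α-carbon (future C3', already carrying C2' as an ester and C4' with ring A') ends on D6.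

## Retrosynthesis

**Phenol release.** The last cut is at the four benzylic O–CH2Ph bonds: target 33 comes from tetrabenzyl ether 32. Benzyl ethers are chosen over silyl ethers (lost to fluoride in the aryne step) and over methyl ethers (not distinguishable from the D2 and ring B methoxy groups). The forward step must only be a neutral hydrogenolysis that leaves the C4–H and the two pyran rings alone.

**Chroman 1.** C2 of 32 is taken back to the lactol 31, and 31 is cut at C3–C4 and O1–C2. This leads to the ortho-hydroxybenzhydrol 29, reacting as its quinone methide 30, and the ring B arylacetaldehyde 28. Cutting C4–D1 instead would need a doubly ortho-substituted ring D nucleophile and would discard the ketone that the aryne step supplies. Cutting C4–C4a is weighed under Alternative 1. The chosen cut removes ring B, C2, C3 and both stereocentres in one operation. The forward reaction must be an amine-catalysed addition of the enamine of 28 to 30 in which the catalyst fixes C3 and C4 and the trans arrangement.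

**C4 oxidation level and chroman 2.** Benzhydrol 29 comes from the ortho-hydroxybenzophenone 24 by hydride reduction; the carbinol configuration is irrelevant because it is erased in 30. In 24 the O1'–C2' bond is cut to the diphenol alcohol 23, which comes from the bis-methoxymethyl ether 22. Holding C4 as a ketone through these steps is preferred to carrying a benzhydrol, which would ionise under the acid needed to unmask the phenols and would compete in the etherification. The forward ring closure is a Mitsunobu 6-exo displacement by the ring A' phenol.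

**C3'.** The alcohol 22 is traced to the racemic α-aryl aldehyde 21, which comes from the ketoester 19 through diol 20 by full reduction and re-oxidation. An aldehyde at C2' is chosen because its α-centre racemises under base, so the whole racemate can be funnelled to the R alcohol by asymmetric hydrogenation. No stoichiometric auxiliary is then needed at a centre that the aryne step necessarily forms racemic. The forward step must distinguish the ortho-substituted ring D from the benzyl group at the α-carbon and leave the hindered diaryl ketone untouched.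

**Key disconnection.** In 19 the D6–C3' and D1–C4 bonds are cut together. This gives the β-ketoester 17 and the aryne 18, released from the ortho-silylaryl triflate 8. No other cut forms two carbon–arene bonds on adjacent positions with the regiochemistry dictated by a substituent already present, and it reaches the position meta to both oxygens. The precursors are an arene with no carbon substituent and an acyclic ketoester. The forward reaction must show attack of the enolate carbon at the aryne carbon remote from the methoxy group, and acyl transfer in preference to simple arylation.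

**Ketoester 17.** The C4'–C3' bond is cut to the aroylacetate 12 and the aldehyde 15, joined by condensation to 16 and conjugate reduction. This avoids a labile 2,4-dialkoxybenzyl halide and any dialkylation. Ester 12 comes from acetophenone 11 by carboxymethylation, and 11 from 2,4-dihydroxyacetophenone 9 through 10. Aldehyde 15 comes from 2,4-dihydroxybenzaldehyde 13 through 14. In both series the chelated 2-hydroxy group allows selective 4-O-benzylation.

**Aryne precursor 8.** Benzyl ether 8 comes from phenol 7. Phenol 7 is made from 2-bromo-6-methoxyhydroquinone 3 by moving a silyl group from oxygen to the bromine-bearing carbon and triflating the oxygen so freed. Diol 3 comes from 5-bromovanillin 1 by Dakin oxidation. The bromine of 1 marks the silyl position unambiguously. Directed metalation of a 3-benzyloxy-5-methoxyphenol derivative would instead have to choose between two nearly equivalent sites flanked by the benzyloxy and methoxy groups.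

**Aldehyde 28.** The C2–C3 bond of the arylacetaldehyde is cut by a one-carbon Wittig homologation: 28 from enol ether 27, from benzyl ether 26, from 2-hydroxy-4,5-dimethoxybenzaldehyde 25.

## Roads not taken

Alternative 1: The C4–C4a bond of chroman 1 is cut. The precursor is the acyclic carbinol A1, in which O1 and C2 are already present as a 3-benzyloxyphenyl ether and C4 is a benzylic alcohol on ring D. Acid would ionise the carbinol, and the ring A carbon para to the benzyloxy group would close the pyran to give A2, which is identical with compound 32.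
- Merits: the carbinol configuration does not matter, C4 is set from C3 by attack anti to ring B so the trans pair arises without a chiral catalyst, and the step lands on the penultimate compound.
- Weak points: the ortho-benzyloxy oxygen of ring B can capture the cation in a five-membered closure, and attack at the ring A carbon between the two oxygens would give the 5-oxygenated isomer. A1 itself would need a metallated, doubly ortho-substituted ring D (already carrying chroman 2) added to an aldehyde bearing an α-aryl and a β-aryloxy group, which invites enolisation at C3 and β-elimination of the aryloxide. The placement of carbon at D1 and D6 is left unsolved.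
- Comparison: in the endgame this road is as good as or better than the chosen one, since it needs no catalytic annulation on a hindered quinone methide. Against this, the chosen plan builds the ring D substitution pattern convergently from three simple arenes and controls C3 catalytically, both of which Alternative 1 still owes.

Alternative 2: Ring D is built by cutting D1–D2 and D5–D6. The ynone A3 (ketone carbon = C4 on ring A, alkyne β-carbon bearing finished chroman 2) would react with the diene A4, and loss of methanol and the silyl group would give the benzophenone A5.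
- Merits: regiochemistry follows from the polarity of the partners, D2–OMe and D4–OH arrive differentiated with no aryne-precursor question, and C3' enters as a finished stereocentre. A5 corresponds to compound 24 with the ring A phenol still masked, so the same endgame follows.
- Weak points: A3 requires chroman 2 to be made first as a single enantiomer with an ethynyl group at C3', a longer linear sequence through epimerisable intermediates. The stereocentre of A3 is propargylic and γ to the ynone carbonyl, so base or heat can scramble it through the allenone. The β-carbon carries a secondary alkyl group, which slows the largely stepwise addition of the sensitive ketene-acetal diene and invites attack at the carbonyl.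
- Comparison: in regiochemical certainty, and in having C3' settled beforehand, Alternative 2 is at least equal. The chosen plan sets against it greater convergence and cheaper building blocks, at the cost of defending the preparation of 8 (solved by the bromine marker) and the dynamic kinetic resolution at C3'.

Alternative 3: The O1–C8a bond is cut. The 3-arylindanone A6 (aryl = ring D carrying chroman 2) would undergo Baeyer–Villiger oxidation with migration of the ring A carbon to give the dihydrocoumarin A7.
- Merits: C4 is fixed early in a rigid ring, no quinone methide is involved, and C3 can then be introduced trans to the C4 aryl group on the lactone enolate.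
- Weak points: the migrating carbon is meta to the benzyloxy group and gets no para-donor assistance, so methylene migration competes. The peracid meets three electron-rich rings. A6 is hard to obtain enantiopure, because it needs a doubly ortho-substituted aryl group added to an indenone-type acceptor. After A7, ring B introduction, lactone reduction and etherification still follow, and ring D must again be assembled beforehand.
- Comparison: for security at C4 this road is the better one. The chosen plan is shorter and installs ring B, C2, C3 and C4 in one step, and it keeps the lactone logic in reserve as a fallback (F10).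

Key step: step 10

Remarks on the chemistry:
- Precursor 8 carries the silyl group and the triflate in exchanged positions relative to the isomer with silicon between the two oxygens; both release the same aryne 18.
- The hands of the chiral catalysts in steps 13 and 20 are assigned by analogy with the accepted facial models; the mirror-image catalysts are equally available should the sense prove opposite.
- Slow rotation about the C4–D1 bond is not treated as a stereochemical element.

## Route

Step 1
Reactants: 1 5-bromovanillin (3-bromo-4-hydroxy-5-methoxybenzaldehyde)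
Product: 3 2-bromo-6-methoxybenzene-1,4-diol, via aryl formate 2 (not isolated)
Conditions: H2O2 (30 % aq.), NaOH, H2O/THF, 0 °C → rt, N2; then HCl
Reagents that add atoms: hydrogen peroxide, OO
Why: Dakin oxidation of a para-hydroxybenzaldehyde: hydroperoxide adds to the aldehyde, the electron-rich aryl group migrates to oxygen and formate 2 is saponified in the flask; the bromine already marks the future silyl position.

Step 2
Reactants: 3 2-bromo-6-methoxybenzene-1,4-diol
Product: 7 4-hydroxy-2-methoxy-6-(trimethylsilyl)phenyl trifluoromethanesulfonate, via bis-silyl ether 4 (not isolated), via lithium phenoxide 5 (not isolated), via silyloxy triflate 6 (not isolated)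
Conditions: HMDS, 80 °C; n-BuLi, THF, −78 °C; Tf2O, −78 → 0 °C; 1 M aq. HCl, THF, 0 °C
Reagents that add atoms: hexamethyldisilazane, C[Si](C)(C)N[Si](C)(C)C; trifluoromethanesulfonic anhydride, O=S(=O)(OS(=O)(=O)C(F)(F)F)C(F)(F)F
Why: Standard conversion of an ortho-bromophenol into an ortho-silylaryl triflate: bromine–lithium exchange triggers a 1,3 retro-Brook shift from the neighbouring oxygen only, so a single phenoxide 5 is triflated; the remote aryl silyl ether is cleaved on acidic work-up, while the C-silyl group, meta to both donors, resists protodesilylation.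

Step 3
Reactants: 7 4-hydroxy-2-methoxy-6-(trimethylsilyl)phenyl trifluoromethanesulfonate
Product: 8 4-(benzyloxy)-2-methoxy-6-(trimethylsilyl)phenyl trifluoromethanesulfonate
Conditions: BnOH, PPh3, DIAD, THF, 0 °C → rt
Reagents that add atoms: benzyl alcohol, OCc1ccccc1
Why: Mitsunobu etherification of an acidic phenol; neutral conditions avoid any carbonate- or fluoride-induced loss of the silyl triflate.

Step 4
Reactants: 9 2,4-dihydroxyacetophenone
Product: 10 1-[4-(benzyloxy)-2-hydroxyphenyl]ethan-1-one
Conditions: BnBr, K2CO3, acetone, reflux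
Reagents that add atoms: benzyl bromide, BrCc1ccccc1
Why: Williamson etherification; the 2-hydroxy group is hydrogen-bonded to the ketone, so only the 4-hydroxy group is alkylated.

Step 5
Reactants: 10 1-[4-(benzyloxy)-2-hydroxyphenyl]ethan-1-one
Product: 11 1-[4-(benzyloxy)-2-(methoxymethoxy)phenyl]ethan-1-one
Conditions: MOMCl, i-Pr2NEt, CH2Cl2, 0 → 40 °C
Reagents that add atoms: chloromethyl methyl ether, COCCl
Why: Acetal protection of the chelated phenol; the group is inert to CsF, hydride and base and is removed later by aqueous acid without touching benzyl ethers.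

Step 6
Reactants: 11 1-[4-(benzyloxy)-2-(methoxymethoxy)phenyl]ethan-1-one
Product: 12 methyl 3-[4-(benzyloxy)-2-(methoxymethoxy)phenyl]-3-oxopropanoate
Conditions: NaH, (MeO)2CO, toluene, 110 °C; AcOH quench
Reagents that add atoms: dimethyl carbonate, COC(=O)OC
Why: Crossed Claisen condensation of the methyl ketone enolate with dimethyl carbonate, driven by formation of the ketoester enolate.

Step 7
Reactants: 13 2,4-dihydroxybenzaldehyde
Product: 14 4-(benzyloxy)-2-hydroxybenzaldehyde
Conditions: BnBr, NaHCO3, MeCN, 80 °C
Reagents that add atoms: benzyl bromide, BrCc1ccccc1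
Why: Williamson etherification under weak base; the chelated 2-hydroxy group stays free.

Step 8
Reactants: 14 4-(benzyloxy)-2-hydroxybenzaldehyde
Product: 15 4-(benzyloxy)-2-(methoxymethoxy)benzaldehyde
Conditions: MOMCl, i-Pr2NEt, CH2Cl2, 0 °C → rt
Reagents that add atoms: chloromethyl methyl ether, COCCl
Why: Acetal protection as in step 5, so that both ortho phenols can later be released together.

Step 9
Reactants: 12 methyl 3-[4-(benzyloxy)-2-(methoxymethoxy)phenyl]-3-oxopropanoate; 15 4-(benzyloxy)-2-(methoxymethoxy)benzaldehyde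
Product: 17 methyl 2-[4-(benzyloxy)-2-(methoxymethoxy)benzyl]-3-[4-(benzyloxy)-2-(methoxymethoxy)phenyl]-3-oxopropanoate (racemic), via arylidene ketoester 16 (not isolated)
Conditions: piperidine (10 mol %), AcOH (10 mol %), toluene, reflux (Dean–Stark); then Hantzsch ester, 70 °C
Reagents that add atoms: none
Why: Knoevenagel condensation followed by transfer hydrogenation of the doubly activated alkene by the dihydropyridine; this reductive benzylation avoids a labile 2,4-dialkoxybenzyl halide and dialkylation, and the α-centre forms racemic.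

Step 10
Reactants: 17 methyl 2-[4-(benzyloxy)-2-(methoxymethoxy)benzyl]-3-[4-(benzyloxy)-2-(methoxymethoxy)phenyl]-3-oxopropanoate (racemic); 8 4-(benzyloxy)-2-methoxy-6-(trimethylsilyl)phenyl trifluoromethanesulfonate
Product: 19 methyl 2-{5-(benzyloxy)-2-[4-(benzyloxy)-2-(methoxymethoxy)benzoyl]-3-methoxyphenyl}-3-[4-(benzyloxy)-2-(methoxymethoxy)phenyl]propanoate (racemic), via aryne 18 (not isolated)
Conditions: CsF (3 equiv), MeCN, 80 °C (8 1.5 equiv, added slowly)
Reagents that add atoms: none
Why: Fluoride attacks silicon of 8 and triflate leaves, releasing aryne 18 at a low steady concentration. The caesium enolate of 17 adds through carbon to D6, the aryne carbon remote from the methoxy group, because the aryl anion then develops at D1 where the adjacent C–O bond stabilises it inductively; the D4 benzyloxy group is meta to the attacked carbon and has little influence. The D1 anion adds to the aryl ketone to give a benzocyclobutenoxide, which fragments so that the aroyl group ends on D1 and the ester-stabilised carbanion, then protonated, on D6; the four-membered ring is transient, so no ring persists. The net result is insertion of the aryne into the acyl–α-carbon sigma bond, the acyl-alkylation of arynes by β-ketoesters, which is known for α-substituted ketoesters (ring-expansion variant) and for 3-alkoxyarynes carrying a further 5-alkoxy group. The only new stereocentre, C3', forms racemic and is set in step 13. The step needs regioselective attack, secured by the D2 methoxy group, and acyl transfer in preference to protonation of the aryl anion, secured by the intramolecular ketone and an aprotic medium; the acetal and benzyl ethers are inert to CsF.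

Step 11
Reactants: 19 methyl 2-{5-(benzyloxy)-2-[4-(benzyloxy)-2-(methoxymethoxy)benzoyl]-3-methoxyphenyl}-3-[4-(benzyloxy)-2-(methoxymethoxy)phenyl]propanoate (racemic)
Product: 20 2-{5-(benzyloxy)-2-[[4-(benzyloxy)-2-(methoxymethoxy)phenyl](hydroxy)methyl]-3-methoxyphenyl}-3-[4-(benzyloxy)-2-(methoxymethoxy)phenyl]propan-1-ol (racemic diastereomers)
Conditions: LiAlH4, THF, 0 °C → rt; aq. potassium sodium tartrate (KNaC4H4O6) work-up
Reagents that add atoms: none
Why: Exhaustive hydride reduction of ester and ketone; it is chosen because a partial reduction of the ester beside the ketone cannot be stopped reliably, and the neutral work-up keeps the benzhydrol from ionising.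

Step 12
Reactants: 20 2-{5-(benzyloxy)-2-[[4-(benzyloxy)-2-(methoxymethoxy)phenyl](hydroxy)methyl]-3-methoxyphenyl}-3-[4-(benzyloxy)-2-(methoxymethoxy)phenyl]propan-1-ol
Product: 21 2-{5-(benzyloxy)-2-[4-(benzyloxy)-2-(methoxymethoxy)benzoyl]-3-methoxyphenyl}-3-[4-(benzyloxy)-2-(methoxymethoxy)phenyl]propanal (racemic)
Conditions: DMP, NaHCO3, CH2Cl2, 0 °C → rt
Reagents that add atoms: none
Why: Dess–Martin oxidation of both alcohols under buffered conditions gives the enolisable α-aryl aldehyde and restores the diaryl ketone, which then serves as an inert placeholder for C4; 21 is used without storage.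

Step 13
Reactants: 21 2-{5-(benzyloxy)-2-[4-(benzyloxy)-2-(methoxymethoxy)benzoyl]-3-methoxyphenyl}-3-[4-(benzyloxy)-2-(methoxymethoxy)phenyl]propanal (racemic)
Product: 22 {4-(benzyloxy)-2-[(2R)-1-[4-(benzyloxy)-2-(methoxymethoxy)phenyl]-3-hydroxypropan-2-yl]-6-methoxyphenyl}[4-(benzyloxy)-2-(methoxymethoxy)phenyl]methanone
Conditions: H2 (20 atm), RuCl2[(S)-xylBINAP][(S)-DAIPEN] (1 mol %), KOt-Bu (10 mol %), i-PrOH, rt
Reagents that add atoms: none
Why: Dynamic kinetic resolution by asymmetric hydrogenation of a racemic α-aryl aldehyde: alkoxide racemises the α-centre through the enolate faster than reduction, and the chiral diphosphine–diamine hydride of divalent ruthenium reduces one enantiomer preferentially, so C3' is set under catalyst control (R expected; the mirror-image complex is used if the sense is opposite); the tri-ortho-substituted benzophenone is too hindered to be reduced.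

Step 14
Reactants: 22 {4-(benzyloxy)-2-[(2R)-1-[4-(benzyloxy)-2-(methoxymethoxy)phenyl]-3-hydroxypropan-2-yl]-6-methoxyphenyl}[4-(benzyloxy)-2-(methoxymethoxy)phenyl]methanone
Product: 23 [4-(benzyloxy)-2-hydroxyphenyl]{4-(benzyloxy)-2-[(2R)-1-[4-(benzyloxy)-2-hydroxyphenyl]-3-hydroxypropan-2-yl]-6-methoxyphenyl}methanone
Conditions: 3 M aq. HCl, THF, 50 °C
Reagents that add atoms: none
Why: Acid hydrolysis of both aryl methoxymethyl acetals; C3' is no longer enolisable, no benzhydrol is present to ionise, and an aqueous medium keeps the δ-hydroxy ketone from being trapped as a cyclic methyl ketal.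

Step 15
Reactants: 23 [4-(benzyloxy)-2-hydroxyphenyl]{4-(benzyloxy)-2-[(2R)-1-[4-(benzyloxy)-2-hydroxyphenyl]-3-hydroxypropan-2-yl]-6-methoxyphenyl}methanone
Product: 24 [4-(benzyloxy)-2-hydroxyphenyl]{4-(benzyloxy)-2-[(3R)-7-(benzyloxy)chroman-3-yl]-6-methoxyphenyl}methanone
Conditions: PPh3, DIAD, THF, 0 °C → rt
Reagents that add atoms: none
Why: Intramolecular Mitsunobu etherification (6-exo-tet) closes chroman 2 at the primary carbon without touching C3'; the ring A phenol is chelated to the ketone and could only form an eight-membered ring, so it does not compete.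

Step 16
Reactants: 25 2-hydroxy-4,5-dimethoxybenzaldehyde
Product: 26 2-(benzyloxy)-4,5-dimethoxybenzaldehyde
Conditions: BnBr, K2CO3, DMF, 60 °C
Reagents that add atoms: benzyl bromide, BrCc1ccccc1
Why: Williamson etherification of the ring B phenol, so that it leaves in the final hydrogenolysis.

Step 17
Reactants: 26 2-(benzyloxy)-4,5-dimethoxybenzaldehyde
Product: 27 1-(benzyloxy)-4,5-dimethoxy-2-(2-methoxyethenyl)benzene (E/Z mixture)
Conditions: MeOCH2PPh3Cl, KOt-Bu, THF, 0 °C → rt
Reagents that add atoms: (methoxymethyl)triphenylphosphonium chloride, COC[P+](c1ccccc1)(c1ccccc1)c1ccccc1.[Cl-]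
Why: Wittig one-carbon homologation with the methoxymethylene ylide; the alkene geometry is irrelevant.

Step 18
Reactants: 27 1-(benzyloxy)-4,5-dimethoxy-2-(2-methoxyethenyl)benzene
Product: 28 2-[2-(benzyloxy)-4,5-dimethoxyphenyl]acetaldehyde
Conditions: 2 M aq. HCl, THF, rt
Reagents that add atoms: water, O
Why: Enol ether hydrolysis to the arylacetaldehyde, which is prepared shortly before use because electron-rich arylacetaldehydes self-condense on standing.

Step 19
Reactants: 24 [4-(benzyloxy)-2-hydroxyphenyl]{4-(benzyloxy)-2-[(3R)-7-(benzyloxy)chroman-3-yl]-6-methoxyphenyl}methanone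
Product: 29 5-(benzyloxy)-2-[{4-(benzyloxy)-2-[(3R)-7-(benzyloxy)chroman-3-yl]-6-methoxyphenyl}(hydroxy)methyl]phenol (both carbinol epimers)
Conditions: LiAlH4, THF, 0 °C; aq. potassium sodium tartrate (KNaC4H4O6) work-up
Reagents that add atoms: none
Why: Hydride reduction of the hindered ortho-hydroxybenzophenone at low temperature; the carbinol configuration is irrelevant because it is erased in the next step, and the crude benzhydrol is used at once.

Step 20
Reactants: 29 5-(benzyloxy)-2-[{4-(benzyloxy)-2-[(3R)-7-(benzyloxy)chroman-3-yl]-6-methoxyphenyl}(hydroxy)methyl]phenol; 28 2-[2-(benzyloxy)-4,5-dimethoxyphenyl]acetaldehyde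
Product: 31 (3R,4S)-7-(benzyloxy)-3-[2-(benzyloxy)-4,5-dimethoxyphenyl]-4-{4-(benzyloxy)-2-[(3R)-7-(benzyloxy)chroman-3-yl]-6-methoxyphenyl}chroman-2-ol (both anomers), via ortho-quinone methide 30 (not isolated)
Conditions: (R)-α,α-diphenylprolinol trimethylsilyl ether (20 mol %), PhCO2H (20 mol %), CH2Cl2, rt (28 3 equiv, slow addition)
Reagents that add atoms: none
Why: Amine-catalysed formal [4+2] annulation of an aldehyde with an ortho-quinone methide formed in the flask: the acid ionises 29 to 30, the E-enamine of 28 adds through its unshielded face to the methide carbon (C3–C4 bond) and the phenoxide closes onto the iminium carbon (O1–C2), with hydrolysis giving the lactol; the catalyst sets C3 and C4 with the topicity of the syn-selective conjugate additions of such enamines, which corresponds to trans-(3R,4S), and any cis isomer can equilibrate at C3 through the open hydroxy aldehyde.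

Step 21
Reactants: 31 (3R,4S)-7-(benzyloxy)-3-[2-(benzyloxy)-4,5-dimethoxyphenyl]-4-{4-(benzyloxy)-2-[(3R)-7-(benzyloxy)chroman-3-yl]-6-methoxyphenyl}chroman-2-ol
Product: 32 (3R,4S)-7-(benzyloxy)-3-[2-(benzyloxy)-4,5-dimethoxyphenyl]-4-{4-(benzyloxy)-2-[(3R)-7-(benzyloxy)chroman-3-yl]-6-methoxyphenyl}chroman
Conditions: Et3SiH, BF3·OEt2, CH2Cl2, −78 → −20 °C
Reagents that add atoms: none
Why: Ionic hydrogenation of the lactol through the cyclic oxocarbenium ion; C2 becomes a methylene group, and the trans arrangement is retained.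

Step 22
Reactants: 32 (3R,4S)-7-(benzyloxy)-3-[2-(benzyloxy)-4,5-dimethoxyphenyl]-4-{4-(benzyloxy)-2-[(3R)-7-(benzyloxy)chroman-3-yl]-6-methoxyphenyl}chroman
Product: 33 (3R,4S)-3-(2-hydroxy-4,5-dimethoxyphenyl)-4-{4-hydroxy-2-[(3R)-7-hydroxychroman-3-yl]-6-methoxyphenyl}chroman-7-ol
Conditions: H2 (1 atm), Pd/C (10 wt %), EtOAc/MeOH, rt
Reagents that add atoms: none
Why: Hydrogenolysis of the four aryl benzyl ethers under neutral conditions; the methyl ethers, the alkyl aryl ether bonds of both pyrans and the C4–H bond are not cleaved.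

## Compound list

1 | 5-bromovanillin (3-bromo-4-hydroxy-5-methoxybenzaldehyde) | COc1cc(C=O)cc(Br)c1O | starting material
2 | 3-bromo-4-hydroxy-5-methoxyphenyl formate | COc1cc(OC=O)cc(Br)c1O | intermediate
3 | 2-bromo-6-methoxybenzene-1,4-diol | COc1cc(O)cc(Br)c1O | intermediate
4 | 1-bromo-3-methoxy-2,5-bis(trimethylsilyloxy)benzene | COc1cc(O[Si](C)(C)C)cc(Br)c1O[Si](C)(C)C | intermediate
5 | lithium 2-methoxy-6-(trimethylsilyl)-4-(trimethylsilyloxy)phenolate | COc1cc(O[Si](C)(C)C)cc([Si](C)(C)C)c1[O-].[Li+] | intermediate
6 | 2-methoxy-6-(trimethylsilyl)-4-(trimethylsilyloxy)phenyl trifluoromethanesulfonate | COc1cc(O[Si](C)(C)C)cc([Si](C)(C)C)c1OS(=O)(=O)C(F)(F)F | intermediate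
7 | 4-hydroxy-2-methoxy-6-(trimethylsilyl)phenyl trifluoromethanesulfonate | COc1cc(O)cc([Si](C)(C)C)c1OS(=O)(=O)C(F)(F)F | intermediate
8 | 4-(benzyloxy)-2-methoxy-6-(trimethylsilyl)phenyl trifluoromethanesulfonate | COc1cc(OCc2ccccc2)cc([Si](C)(C)C)c1OS(=O)(=O)C(F)(F)F | intermediate
9 | 2,4-dihydroxyacetophenone | CC(=O)c1ccc(O)cc1O | starting material
10 | 1-[4-(benzyloxy)-2-hydroxyphenyl]ethan-1-one | CC(=O)c1ccc(OCc2ccccc2)cc1O | intermediate
11 | 1-[4-(benzyloxy)-2-(methoxymethoxy)phenyl]ethan-1-one | CC(=O)c1ccc(OCc2ccccc2)cc1OCOC | intermediate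
12 | methyl 3-[4-(benzyloxy)-2-(methoxymethoxy)phenyl]-3-oxopropanoate | COC(=O)CC(=O)c1ccc(OCc2ccccc2)cc1OCOC | intermediate
13 | 2,4-dihydroxybenzaldehyde | O=Cc1ccc(O)cc1O | starting material
14 | 4-(benzyloxy)-2-hydroxybenzaldehyde | O=Cc1ccc(OCc2ccccc2)cc1O | intermediate
15 | 4-(benzyloxy)-2-(methoxymethoxy)benzaldehyde | COCOc1cc(OCc2ccccc2)ccc1C=O | intermediate
16 | methyl 2-[4-(benzyloxy)-2-(methoxymethoxy)benzoyl]-3-[4-(benzyloxy)-2-(methoxymethoxy)phenyl]prop-2-enoate (E/Z mixture) | COC(=O)C(=Cc1ccc(OCc2ccccc2)cc1OCOC)C(=O)c1ccc(OCc2ccccc2)cc1OCOC | intermediate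
17 | methyl 2-[4-(benzyloxy)-2-(methoxymethoxy)benzyl]-3-[4-(benzyloxy)-2-(methoxymethoxy)phenyl]-3-oxopropanoate (racemic) | COC(=O)C(Cc1ccc(OCc2ccccc2)cc1OCOC)C(=O)c1ccc(OCc2ccccc2)cc1OCOC | intermediate
18 | 5-(benzyloxy)-3-methoxybenzyne (1,2-didehydrobenzene numbering) | COC1=CC(OCc2ccccc2)=CC#C1 | intermediate
19 | methyl 2-{5-(benzyloxy)-2-[4-(benzyloxy)-2-(methoxymethoxy)benzoyl]-3-methoxyphenyl}-3-[4-(benzyloxy)-2-(methoxymethoxy)phenyl]propanoate (racemic) | COC(=O)C(Cc1ccc(OCc2ccccc2)cc1OCOC)c1cc(OCc2ccccc2)cc(OC)c1C(=O)c1ccc(OCc2ccccc2)cc1OCOC | intermediate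
20 | 2-{5-(benzyloxy)-2-[[4-(benzyloxy)-2-(methoxymethoxy)phenyl](hydroxy)methyl]-3-methoxyphenyl}-3-[4-(benzyloxy)-2-(methoxymethoxy)phenyl]propan-1-ol (racemic diastereomers) | OCC(Cc1ccc(OCc2ccccc2)cc1OCOC)c1cc(OCc2ccccc2)cc(OC)c1C(O)c1ccc(OCc2ccccc2)cc1OCOC | intermediate
21 | 2-{5-(benzyloxy)-2-[4-(benzyloxy)-2-(methoxymethoxy)benzoyl]-3-methoxyphenyl}-3-[4-(benzyloxy)-2-(methoxymethoxy)phenyl]propanal (racemic) | O=CC(Cc1ccc(OCc2ccccc2)cc1OCOC)c1cc(OCc2ccccc2)cc(OC)c1C(=O)c1ccc(OCc2ccccc2)cc1OCOC | intermediate
22 | {4-(benzyloxy)-2-[(2R)-1-[4-(benzyloxy)-2-(methoxymethoxy)phenyl]-3-hydroxypropan-2-yl]-6-methoxyphenyl}[4-(benzyloxy)-2-(methoxymethoxy)phenyl]methanone | OC[C@H](Cc1ccc(OCc2ccccc2)cc1OCOC)c1cc(OCc2ccccc2)cc(OC)c1C(=O)c1ccc(OCc2ccccc2)cc1OCOC | intermediate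
23 | [4-(benzyloxy)-2-hydroxyphenyl]{4-(benzyloxy)-2-[(2R)-1-[4-(benzyloxy)-2-hydroxyphenyl]-3-hydroxypropan-2-yl]-6-methoxyphenyl}methanone | OC[C@H](Cc1ccc(OCc2ccccc2)cc1O)c1cc(OCc2ccccc2)cc(OC)c1C(=O)c1ccc(OCc2ccccc2)cc1O | intermediate
24 | [4-(benzyloxy)-2-hydroxyphenyl]{4-(benzyloxy)-2-[(3R)-7-(benzyloxy)chroman-3-yl]-6-methoxyphenyl}methanone | COc1cc(OCc2ccccc2)cc([C@@H]2COc3cc(OCc4ccccc4)ccc3C2)c1C(=O)c1ccc(OCc2ccccc2)cc1O | intermediate
25 | 2-hydroxy-4,5-dimethoxybenzaldehyde | COc1cc(O)c(C=O)cc1OC | starting material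
26 | 2-(benzyloxy)-4,5-dimethoxybenzaldehyde | COc1cc(OCc2ccccc2)c(C=O)cc1OC | intermediate
27 | 1-(benzyloxy)-4,5-dimethoxy-2-(2-methoxyethenyl)benzene (E/Z mixture) | COC=Cc1cc(OC)c(OC)cc1OCc1ccccc1 | intermediate
28 | 2-[2-(benzyloxy)-4,5-dimethoxyphenyl]acetaldehyde | O=CCc1cc(OC)c(OC)cc1OCc1ccccc1 | intermediate
29 | 5-(benzyloxy)-2-[{4-(benzyloxy)-2-[(3R)-7-(benzyloxy)chroman-3-yl]-6-methoxyphenyl}(hydroxy)methyl]phenol (both carbinol epimers) | COc1cc(OCc2ccccc2)cc([C@@H]2COc3cc(OCc4ccccc4)ccc3C2)c1C(O)c1ccc(OCc2ccccc2)cc1O | intermediate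
30 | 3-(benzyloxy)-6-({4-(benzyloxy)-2-[(3R)-7-(benzyloxy)chroman-3-yl]-6-methoxyphenyl}methylidene)cyclohexa-2,4-dien-1-one | COc1cc(OCc2ccccc2)cc([C@@H]2COc3cc(OCc4ccccc4)ccc3C2)c1C=C1C=CC(OCc2ccccc2)=CC1=O | intermediate
31 | (3R,4S)-7-(benzyloxy)-3-[2-(benzyloxy)-4,5-dimethoxyphenyl]-4-{4-(benzyloxy)-2-[(3R)-7-(benzyloxy)chroman-3-yl]-6-methoxyphenyl}chroman-2-ol (both anomers) | COc1cc(OCc2ccccc2)c([C@@H]2C(O)Oc3cc(OCc4ccccc4)ccc3[C@H]2c2c(OC)cc(OCc3ccccc3)cc2[C@@H]2COc3cc(OCc4ccccc4)ccc3C2)cc1OC | intermediate
32 | (3R,4S)-7-(benzyloxy)-3-[2-(benzyloxy)-4,5-dimethoxyphenyl]-4-{4-(benzyloxy)-2-[(3R)-7-(benzyloxy)chroman-3-yl]-6-methoxyphenyl}chroman | COc1cc(OCc2ccccc2)c([C@@H]2COc3cc(OCc4ccccc4)ccc3[C@H]2c2c(OC)cc(OCc3ccccc3)cc2[C@@H]2COc3cc(OCc4ccccc4)ccc3C2)cc1OC | intermediate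
33 | (3R,4S)-3-(2-hydroxy-4,5-dimethoxyphenyl)-4-{4-hydroxy-2-[(3R)-7-hydroxychroman-3-yl]-6-methoxyphenyl}chroman-7-ol (CNP0266829.1) | COc1cc(O)c([C@@H]2COc3cc(O)ccc3[C@H]2c2c(OC)cc(O)cc2[C@@H]2COc3cc(O)ccc3C2)cc1OC | target

## Step count and risks

Total: 22 steps. Longest linear sequence: 14 steps (from 9: steps 4, 5, 6, 9, 10, 11, 12, 13, 14, 15, 19, 20, 21, 22).

**Step 10 (key step).** The most likely failure is arrest after C-arylation: the aryl anion at D1 is protonated before it adds to the hindered, electron-rich aryl ketone, or the enolate reacts through oxygen. Both are favoured by the congestion at the tertiary enolate carbon of 17.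
Fallback, from 12 and 8, returning at 19: the insertion is run on the unsubstituted ketoester and the benzyl group is added afterwards.
- Ketoester 12 and 8 with CsF in MeCN at 80 °C should give methyl 2-{5-(benzyloxy)-2-[4-(benzyloxy)-2-(methoxymethoxy)benzoyl]-3-methoxyphenyl}acetate F1.
- Aldehyde 15 is reduced (NaBH4, MeOH) to [4-(benzyloxy)-2-(methoxymethoxy)phenyl]methanol F2 and converted (CBr4, PPh3, CH2Cl2, 0 °C) into 4-(benzyloxy)-1-(bromomethyl)-2-(methoxymethoxy)benzene F3, used at once.
- The sodium enolate of F1 (NaHMDS, THF, −78 °C) is alkylated with F3 to give 19.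

**Step 20.** Addition to the strongly stabilised quinone methide 30, whose methide carbon is shielded by the twisted, doubly ortho-substituted ring D, may be slow. Self-condensation of 28 on the amine would then take over, and facial discrimination may be eroded.
Fallback, from 29 and 27, returning at 32: the quinone methide is activated by a chiral phosphoric acid, for example 3,3'-bis(2,4,6-triisopropylphenyl)-1,1'-binaphthyl-2,2'-diyl hydrogen phosphate (enantiomer chosen for the 3R,4S configuration of F9), and intercepted by the preformed enol ether 27 in an inverse-demand hetero-Diels–Alder reaction. This should give (3R,4S)-7-(benzyloxy)-3-[2-(benzyloxy)-4,5-dimethoxyphenyl]-4-{4-(benzyloxy)-2-[(3R)-7-(benzyloxy)chroman-3-yl]-6-methoxyphenyl}-2-methoxychroman F9. Ionic hydrogenation under the conditions of step 21 gives 32. If catalyst control falls short, the fixed C3' centre makes the unwanted trans isomer a diastereomer that can be removed by chromatography.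

**Step 13.** Discrimination between the bulky ortho-substituted ring D and the benzyl group at the α-carbon may be insufficient, or the ketone may be partly reduced over long reaction times.
Fallback, from 19, returning at 22: the racemate is converged through a ketene.
- Ester 19 is saponified (LiOH, THF/H2O) to 2-{5-(benzyloxy)-2-[4-(benzyloxy)-2-(methoxymethoxy)benzoyl]-3-methoxyphenyl}-3-[4-(benzyloxy)-2-(methoxymethoxy)phenyl]propanoic acid F4.
- F4 is converted with oxalyl chloride into the propanoyl chloride F5 and dehydrochlorinated with Et3N to the aryl(benzyl)ketene F6.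
- (R)-Pantolactone adds to F6 at −78 °C with diastereoselective protonation, which should give (3R)-4,4-dimethyl-2-oxooxolan-3-yl (2R)-2-{5-(benzyloxy)-2-[4-(benzyloxy)-2-(methoxymethoxy)benzoyl]-3-methoxyphenyl}-3-[4-(benzyloxy)-2-(methoxymethoxy)phenyl]propanoate F7.
- LiAlH4 reduces F7 to the (2R)-configured diol F8 (both carbinol epimers), and MnO2 re-oxidises only the benzylic carbinol to give 22.

**Step 21.** The oxocarbenium ion may lose the C3 proton to an enol ether that oligomerises, or the Lewis acid may begin to cleave benzyl ethers before hydride transfer is complete.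
Fallback, from 31, returning at 32: lactol 31 is oxidised (PhI(OAc)2, cat. TEMPO) to (3R,4S)-7-(benzyloxy)-3-[2-(benzyloxy)-4,5-dimethoxyphenyl]-4-{4-(benzyloxy)-2-[(3R)-7-(benzyloxy)chroman-3-yl]-6-methoxyphenyl}chroman-2-one F10. This is reduced (LiAlH4, THF, 0 °C) to (2R,3S)-2-[2-(benzyloxy)-4,5-dimethoxyphenyl]-3-[4-(benzyloxy)-2-hydroxyphenyl]-3-{4-(benzyloxy)-2-[(3R)-7-(benzyloxy)chroman-3-yl]-6-methoxyphenyl}propan-1-ol F11. Mitsunobu closure (PPh3, DIAD) of F11 gives 32.

## Further compounds

F1 | step 10 | methyl 2-{5-(benzyloxy)-2-[4-(benzyloxy)-2-(methoxymethoxy)benzoyl]-3-methoxyphenyl}acetate | COC(=O)Cc1cc(OCc2ccccc2)cc(OC)c1C(=O)c1ccc(OCc2ccccc2)cc1OCOC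
F2 | step 10 | [4-(benzyloxy)-2-(methoxymethoxy)phenyl]methanol | COCOc1cc(OCc2ccccc2)ccc1CO
F3 | step 10 | 4-(benzyloxy)-1-(bromomethyl)-2-(methoxymethoxy)benzene | COCOc1cc(OCc2ccccc2)ccc1CBr
F4 | step 13 | 2-{5-(benzyloxy)-2-[4-(benzyloxy)-2-(methoxymethoxy)benzoyl]-3-methoxyphenyl}-3-[4-(benzyloxy)-2-(methoxymethoxy)phenyl]propanoic acid (racemic) | OC(=O)C(Cc1ccc(OCc2ccccc2)cc1OCOC)c1cc(OCc2ccccc2)cc(OC)c1C(=O)c1ccc(OCc2ccccc2)cc1OCOC
F5 | step 13 | 2-{5-(benzyloxy)-2-[4-(benzyloxy)-2-(methoxymethoxy)benzoyl]-3-methoxyphenyl}-3-[4-(benzyloxy)-2-(methoxymethoxy)phenyl]propanoyl chloride (racemic) | ClC(=O)C(Cc1ccc(OCc2ccccc2)cc1OCOC)c1cc(OCc2ccccc2)cc(OC)c1C(=O)c1ccc(OCc2ccccc2)cc1OCOC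
F6 | step 13 | 2-{5-(benzyloxy)-2-[4-(benzyloxy)-2-(methoxymethoxy)benzoyl]-3-methoxyphenyl}-3-[4-(benzyloxy)-2-(methoxymethoxy)phenyl]prop-1-en-1-one (ketene) | O=C=C(Cc1ccc(OCc2ccccc2)cc1OCOC)c1cc(OCc2ccccc2)cc(OC)c1C(=O)c1ccc(OCc2ccccc2)cc1OCOC
F7 | step 13 | (3R)-4,4-dimethyl-2-oxooxolan-3-yl (2R)-2-{5-(benzyloxy)-2-[4-(benzyloxy)-2-(methoxymethoxy)benzoyl]-3-methoxyphenyl}-3-[4-(benzyloxy)-2-(methoxymethoxy)phenyl]propanoate | O=C(O[C@H]1C(=O)OCC1(C)C)[C@H](Cc1ccc(OCc2ccccc2)cc1OCOC)c1cc(OCc2ccccc2)cc(OC)c1C(=O)c1ccc(OCc2ccccc2)cc1OCOC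
F8 | step 13 | (2R)-2-{5-(benzyloxy)-2-[[4-(benzyloxy)-2-(methoxymethoxy)phenyl](hydroxy)methyl]-3-methoxyphenyl}-3-[4-(benzyloxy)-2-(methoxymethoxy)phenyl]propan-1-ol (both carbinol epimers) | OC[C@H](Cc1ccc(OCc2ccccc2)cc1OCOC)c1cc(OCc2ccccc2)cc(OC)c1C(O)c1ccc(OCc2ccccc2)cc1OCOC
F9 | step 20 | (3R,4S)-7-(benzyloxy)-3-[2-(benzyloxy)-4,5-dimethoxyphenyl]-4-{4-(benzyloxy)-2-[(3R)-7-(benzyloxy)chroman-3-yl]-6-methoxyphenyl}-2-methoxychroman (both anomers) | COc1cc(OCc2ccccc2)c([C@@H]2C(OC)Oc3cc(OCc4ccccc4)ccc3[C@H]2c2c(OC)cc(OCc3ccccc3)cc2[C@@H]2COc3cc(OCc4ccccc4)ccc3C2)cc1OC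
F10 | step 21 | (3R,4S)-7-(benzyloxy)-3-[2-(benzyloxy)-4,5-dimethoxyphenyl]-4-{4-(benzyloxy)-2-[(3R)-7-(benzyloxy)chroman-3-yl]-6-methoxyphenyl}chroman-2-one | COc1cc(OCc2ccccc2)c([C@@H]2C(=O)Oc3cc(OCc4ccccc4)ccc3[C@H]2c2c(OC)cc(OCc3ccccc3)cc2[C@@H]2COc3cc(OCc4ccccc4)ccc3C2)cc1OC
F11 | step 21 | (2R,3S)-2-[2-(benzyloxy)-4,5-dimethoxyphenyl]-3-[4-(benzyloxy)-2-hydroxyphenyl]-3-{4-(benzyloxy)-2-[(3R)-7-(benzyloxy)chroman-3-yl]-6-methoxyphenyl}propan-1-ol | COc1cc(OCc2ccccc2)c([C@H](CO)[C@@H](c2ccc(OCc3ccccc3)cc2O)c2c(OC)cc(OCc3ccccc3)cc2[C@@H]2COc3cc(OCc4ccccc4)ccc3C2)cc1OC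
A1 | alternative 1 | (2R)-1-{4-(benzyloxy)-2-[(3R)-7-(benzyloxy)chroman-3-yl]-6-methoxyphenyl}-2-[2-(benzyloxy)-4,5-dimethoxyphenyl]-3-[3-(benzyloxy)phenoxy]propan-1-ol (both carbinol epimers) | OC(c1c(OC)cc(OCc2ccccc2)cc1[C@@H]1COc2cc(OCc3ccccc3)ccc2C1)[C@@H](COc1cccc(OCc2ccccc2)c1)c1cc(OC)c(OC)cc1OCc1ccccc1
A2 | alternative 1 | (3R,4S)-7-(benzyloxy)-3-[2-(benzyloxy)-4,5-dimethoxyphenyl]-4-{4-(benzyloxy)-2-[(3R)-7-(benzyloxy)chroman-3-yl]-6-methoxyphenyl}chroman | COc1cc(OCc2ccccc2)c([C@@H]2COc3cc(OCc4ccccc4)ccc3[C@H]2c2c(OC)cc(OCc3ccccc3)cc2[C@@H]2COc3cc(OCc4ccccc4)ccc3C2)cc1OC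
A3 | alternative 2 | 1-[4-(benzyloxy)-2-(methoxymethoxy)phenyl]-3-[(3R)-7-(benzyloxy)chroman-3-yl]prop-2-yn-1-one | COCOc1cc(OCc2ccccc2)ccc1C(=O)C#C[C@@H]1COc2cc(OCc3ccccc3)ccc2C1
A4 | alternative 2 | 1,1-dimethoxy-3-(trimethylsilyloxy)buta-1,3-diene | COC(OC)=CC(=C)O[Si](C)(C)C
A5 | alternative 2 | [4-(benzyloxy)-2-(methoxymethoxy)phenyl]{2-[(3R)-7-(benzyloxy)chroman-3-yl]-4-hydroxy-6-methoxyphenyl}methanone | COCOc1cc(OCc2ccccc2)ccc1C(=O)c1c(OC)cc(O)cc1[C@@H]1COc2cc(OCc3ccccc3)ccc2C1
A6 | alternative 3 | (3S)-6-(benzyloxy)-3-{4-(benzyloxy)-2-[(3R)-7-(benzyloxy)chroman-3-yl]-6-methoxyphenyl}indan-1-one | O=C1C[C@H](c2c(OC)cc(OCc3ccccc3)cc2[C@@H]2COc3cc(OCc4ccccc4)ccc3C2)c2ccc(OCc3ccccc3)cc21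
A7 | alternative 3 | (4S)-7-(benzyloxy)-4-{4-(benzyloxy)-2-[(3R)-7-(benzyloxy)chroman-3-yl]-6-methoxyphenyl}chroman-2-one | O=C1C[C@H](c2c(OC)cc(OCc3ccccc3)cc2[C@@H]2COc3cc(OCc4ccccc4)ccc3C2)c2ccc(OCc3ccccc3)cc2O1
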